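**Plan**

- Retrosynthesis: cut the acetate O–acyl bond on C3 of the butanoyl chain, then the C3–H bond (carbinol back to ketone), then the aryl O–C1 acyl bond, and last the bond from the ring carbon ortho to the phenol oxygen to the prenyl CH2.
- Forward: the benzene ring is bought and no ring is made; the prenyl group goes onto the ring carbon next to the phenol oxygen, the four-carbon 3-oxobutanoyl chain is attached to that oxygen, the ketone is reduced and the alcohol is acetylated.
- Enabling feature: the only stereocentre is C3 of the butanoyl chain, an oxygen-bearing carbon between a methyl group and a CH2–C(=O)OAr arm. This maps onto a 3-oxobutanoate whose two ketone substituents differ clearly in size.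
- Stereochemistry: an (S)-selective ketoreductase adds hydride to the re face of the C3 ketone; the final acetylation touches only oxygen and keeps the configuration.

Key step: step 3

Assumption: a hydrolase-free, NADPH-dependent ketoreductase of Prelog selectivity that accepts the bulky aryl ester is taken from a commercial screening panel; its sense of induction is taken to be the one such enzymes show on alkyl 3-oxobutanoates.

**Step 1**
Reactants: 1 methyl (E)-3-(4-hydroxyphenyl)prop-2-enoate (methyl (E)-4-hydroxycinnamate); 2 1-bromo-3-methylbut-2-ene (prenyl bromide)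
Product: 5 methyl (E)-3-[4-hydroxy-3-(3-methylbut-2-enyl)phenyl]prop-2-enoate, via sodium phenoxide 3 (not isolated), via ortho-dienone 4 (not isolated)
Conditions: NaH (1.05 equiv), toluene, 0 °C to rt; then 2 (0.9 equiv), rt to 40 °C, 20 h; aq. NH4Cl
Reagents that add atoms: sodium hydride, [Na+].[H-] (its sodium is carried only in 3)
Why: Ortho-C-alkylation of a phenoxide: in toluene the tight sodium ion pair shields oxygen, so the allylic bromide should be attacked in an SN2 reaction by the ortho carbon (para is blocked), and the dienone 4 tautomerises back to the phenol.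

**Step 2**
Reactants: 5 methyl (E)-3-[4-hydroxy-3-(3-methylbut-2-enyl)phenyl]prop-2-enoate; 6 2,2,6-trimethyl-4H-1,3-dioxin-4-one
Product: 8 methyl (E)-3-[3-(3-methylbut-2-enyl)-4-(3-oxobutanoyloxy)phenyl]prop-2-enoate, via acetylketene 7 (not isolated)
Conditions: 6 (1.5 equiv), toluene, 110 °C, acetone distilled off, 1–2 h
Reagents that add atoms: none
Why: Acetoacetylation through acetylketene: thermal retro-hetero-Diels–Alder of the dioxinone releases the ketene, which the phenol should trap by O-acylation under neutral conditions that leave both alkenes and the methyl ester alone.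

**Step 3**
Reactants: 8 methyl (E)-3-[3-(3-methylbut-2-enyl)-4-(3-oxobutanoyloxy)phenyl]prop-2-enoate
Product: 9 methyl (E)-3-[4-[(3S)-3-hydroxybutanoyl]oxy-3-(3-methylbut-2-enyl)phenyl]prop-2-enoate
Conditions: Prelog-selective ketoreductase (hydrolase-free lyophilisate), NADP+ (cat.), i-PrOH/0.1 M KH2PO4–K2HPO4 buffer pH 6.3 (1:4), 30 °C; EtOAc extraction
Reagents that add atoms: none
Why: Enzyme-bound NADPH transfers its C4 hydride to the re face of the C3 carbonyl of 8 while an active-site acid protonates the oxygen, and the same enzyme oxidises isopropanol to return NADPH. The closest known reaction is the ketoreductase (alcohol dehydrogenase) reduction of alkyl acetoacetates to (S)-3-hydroxybutanoates, the standard enzymatic asymmetric β-keto ester reduction. No ring is closed and no skeletal bond is formed; only the C3–H bond is made. The new C3 stereocentre is controlled by the enzyme's binding pockets, with the methyl group in the small pocket and the CH2–CO2Ar arm in the large one, so the alcohol should be the (S) enantiomer. The step needs ketone-only chemoselectivity and survival of the aryl ester: the hydride donor is confined to the active site, so the cinnamate and prenyl alkenes and both esters should stay untouched. A pH near 6.3, below the expected pKa of the C2–H, and a hydrolase-free preparation should hold back enolate fragmentation to acetylketene and ester hydrolysis.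

**Step 4**
Reactants: 9 methyl (E)-3-[4-[(3S)-3-hydroxybutanoyl]oxy-3-(3-methylbut-2-enyl)phenyl]prop-2-enoate
Product: 10 methyl (E)-3-[4-[(3S)-3-acetyloxybutanoyl]oxy-3-(3-methylbut-2-enyl)phenyl]prop-2-enoate
Conditions: Ac2O (1.5 equiv), pyridine (3 equiv), CH2Cl2, 0 °C to rt
Reagents that add atoms: acetic anhydride, CC(=O)OC(C)=O
Why: O-Acetylation of a secondary alcohol by nucleophilic acyl substitution; the C3–O bond is not broken, so the (S) configuration is kept, and the weak base without DMAP should not trigger β-elimination to the crotonate.

**Compound list**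

1 | methyl (E)-3-(4-hydroxyphenyl)prop-2-enoate | COC(=O)/C=C/c1ccc(O)cc1 | starting material
2 | 1-bromo-3-methylbut-2-ene | CC(C)=CCBr | starting material
3 | sodium 4-[(E)-3-methoxy-3-oxoprop-1-enyl]phenolate | COC(=O)/C=C/c1ccc([O-])cc1.[Na+] | intermediate (not isolated)
4 | methyl (E)-3-[3-(3-methylbut-2-enyl)-4-oxocyclohexa-1,5-dien-1-yl]prop-2-enoate (racemic at the ring sp3 carbon) | O=C1C=CC(/C=C/C(=O)OC)=CC1CC=C(C)C | intermediate (not isolated)
5 | methyl (E)-3-[4-hydroxy-3-(3-methylbut-2-enyl)phenyl]prop-2-enoate | COC(=O)/C=C/c1ccc(O)c(CC=C(C)C)c1 | intermediate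
6 | 2,2,6-trimethyl-4H-1,3-dioxin-4-one | CC1=CC(=O)OC(C)(C)O1 | starting material
7 | acetylketene (but-1-ene-1,3-dione) | CC(=O)C=C=O | intermediate (not isolated)
8 | methyl (E)-3-[3-(3-methylbut-2-enyl)-4-(3-oxobutanoyloxy)phenyl]prop-2-enoate | COC(=O)/C=C/c1ccc(OC(=O)CC(C)=O)c(CC=C(C)C)c1 | intermediate
9 | methyl (E)-3-[4-[(3S)-3-hydroxybutanoyl]oxy-3-(3-methylbut-2-enyl)phenyl]prop-2-enoate | COC(=O)/C=C/c1ccc(OC(=O)C[C@H](C)O)c(CC=C(C)C)c1 | intermediate
10 | methyl (E)-3-[4-[(3S)-3-acetyloxybutanoyl]oxy-3-(3-methylbut-2-enyl)phenyl]prop-2-enoate | COC(=O)/C=C/c1ccc(OC(=O)C[C@H](C)OC(C)=O)c(CC=C(C)C)c1 | target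

**Count**

Total steps: 4. Longest linear sequence: 4 steps (1 to 10).

**Steps most likely to fail**

1. Step 3. The aryl ester may be cleaved during the biotransformation, by hydrolysis or by enolate fragmentation to the ketene, and turnover of a bulky, poorly water-soluble substrate may be slow. The fallback sets out from phenol 5 and rejoins the route at target 10. Commercial (3S)-3-hydroxybutanoic acid F1 is acetylated (Ac2O, pyridine, then aqueous work-up) to (3S)-3-acetyloxybutanoic acid F2. F2 is then coupled to 5 under Steglich conditions (EDC·HCl, cat. DMAP, CH2Cl2, 0 °C) to give 10 directly. The stereocentre then comes from the chiral pool and the labile aryl 3-oxobutanoate never meets water.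

2. Step 1. The ambident phenoxide may alkylate on oxygen or twice on carbon, and the heterogeneous salt may convert poorly. The fallback sets out from 1 and comes back at 5. Ortho-iodination with N-iodosuccinimide (cat. TsOH, MeCN, rt) should give methyl (E)-3-(4-hydroxy-3-iodophenyl)prop-2-enoate F3. A Stille coupling of F3 with tributyl(3-methylbut-2-enyl)stannane (Pd(PPh3)4, DMF, 90 °C) should then place the prenyl group only where the iodine stood, bonded through its CH2 terminus.

3. Step 2. The aryl 3-oxobutanoate may revert thermally to phenol and ketene, and ketene dimerisation may outrun O-acylation of the hindered, electron-poor phenol. The fallback sets out from 5 and returns at 8. Diketene (4-methylideneoxetan-2-one) with catalytic DMAP in CH2Cl2 at −10 to 0 °C acetoacetylates the phenol by nucleophile-catalysed opening of the β-lactone, without heat; no new compound arises on the way.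

**Further compounds**

F1 | step 3 | (3S)-3-hydroxybutanoic acid | C[C@H](O)CC(=O)O
F2 | step 3 | (3S)-3-acetyloxybutanoic acid | C[C@H](OC(C)=O)CC(=O)O
F3 | step 1 | methyl (E)-3-(4-hydroxy-3-iodophenyl)prop-2-enoate | COC(=O)/C=C/c1ccc(O)c(I)c1
F0 | step 2 | none | none
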